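Two questions stood, one about conversion and one about pH.

| flask | starting material | acid | protic impurity | remark | time |
|---|---|---|---|---|---|
| larch | 0.10 M | 1.5 mM | 0.010 M | run made earlier |  |
| ash | 0.10 M | 2.2 mM | 0.010 M | run made earlier |  |
| flask | 0.10 M | 3.00 mM | 0.0100 M |  | 2.5 d |

| run | time / h | starting material / % | target / % |
|---|---|---|---|
| larch | 3.00 | 72.6 | 11.9 |
| larch | 5.00 | 62.7 | 19.8 |
| larch | 10.0 | 45.4 | 32.3 |
| larch | 20.0 | 27.8 | 49.2 |
| larch | 40.0 | 12.9 | 67.8 |
| ash | 3.00 | 67.1 | 16.1 |
| ash | 10.0 | 37.7 | 38.6 |
| ash | 15.0 | 26.5 | 49.9 |
| ash | 25.0 | 15.3 | 63.0 |
| ash | 40.0 | 7.4 | 75.1 |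

(standard deviation of a reading: 0.5 percentage points)

- acid is the free proton; pH is minus the decimal logarithm of its molar concentration
- a reading or a percentage of target counts all its forms, free or not
- what has gone from starting material into another species counts as reacted, even if it can come back
- a reading of starting material is of its free form alone

1. part of the starting material that has reacted at 2.5 d
2. pH of the solution at 2.5 d

I began with the pseudo-first-order constant k, the target formed per unit of free starting material and per unit time. The ash readings from 15.0 h to 40.0 h gave 0.0687 h⁻¹. Taking k proportional to acid gave 0.0936 h⁻¹ for the flask, so the flask at 29.3 h should stand where ash stood at 40.0 h.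

The shortfall of that ash reading, less the 10.0% that the protic impurity can take, left 7.50%, which I took as parked reversibly. The free share f of the unconverted pool was therefore 49.7%. Assuming that parked material reacts by way of the free form, I defined the pool half-life, the natural logarithm of two over k times f, the time in which free plus parked material halves: 14.9 h. Over the remaining time this gave 98.2% reacted.

The weak link was f held fixed while target grows. Treating parking as an equilibrium, that reading gave a constant of 15.0 M⁻¹, so f falls to about 43.1%, and the mean share gave 98.3%, the number I committed to.

The forecast said 98% (96.5% to 99%) and pH 2.52 (2.47 to 2.62), holding that “free acid stays at the charged level”. I took the same pH on the same ground.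

The flask gave 98.0% reacted and pH 2.52, and what I called parked is the idle adduct.

    weak acid ⇌ conjugate base + acid, settled at all times (K = 4.00 × 10⁻¹⁰ M)
    starting material + acid → weak acid + acid + target (k = 0.425 M⁻¹ min⁻¹)
    starting material + protic impurity → quenched substrate (k = 0.175 M⁻¹ min⁻¹)
    starting material + target ⇌ idle adduct, settled at all times (K = 13.0 M⁻¹)
    starting material → weak acid + target (k = 1.67 × 10⁻⁴ min⁻¹)
    crystals ⇌ weak acid, rate k6*(cs6 - [weak acid]) while solid is left; crystals form when [weak acid] > cs6 (solubility = 3.00 mM, k = 0.120 min⁻¹)

In the flask, the half-life of starting material by its step with acid at the asked time, 0.38 d, is short against 2.5 d, and my pool half-life of 14.9 h is short against 2.5 d as well. Run back from 29.3 h to 25 h, that pool half-life gives 90.9% reacted for the neighbour flask left until then, which stands at 89.1%.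

Readings and results were generated by integration for an exercise; the scatter is artificial.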